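## Retrosynthetic overview

The route rests on ring A, a fully regiodefined acylphloroglucinol (C1' cinnamoyl, C2' OH, C3' side chain, C4' OH, C5' H, C6' OMe), read as a folded polyketide chain.
Cutting C3'–C4' and C1'–C2' turns C2', C3' and the CH2–CH(O)–C(CH3)=CH2 chain into (R)-5-isopropenyl-γ-butyrolactone. The same cuts turn C4'–C5'–C6'(OMe)–C1'–C(=O)–CH=CH–Ar into C2–C6 plus the styryl arm of a 4-methoxy-6-styryl-2-pyranone, so the O6' methyl ether and the free C2'' alcohol need no separate differentiation.
The lactone carries the only stereocentre and comes from D-glutamic acid (retentive diazotisation, methyl ketone, non-basic methylenation). The pyranone comes from 4-methoxy-6-methyl-2-pyranone and O-silylated 4-hydroxybenzaldehyde (vinylogous aldol addition, elimination).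
Ring order: ring B and the pyranone ring are bought, the lactone ring is made first, ring A is formed last at the expense of both heterocycles, and buffered fluoride then frees the 4-OH.

Key step: step 8

Remark: C2'' is read from the SMILES as (R) (O > isopropenyl > CH2Ar > H). C5 of the lactone has the same spatial arrangement and descriptor, as does the α-carbon of D-glutamic acid after retentive deamination. LiN(iPr)2 and LiN(SiMe3)2 are taken as commercial solutions.

## Route

Step 1
Reactants: 1 D-glutamic acid
Product: 2 (R)-5-oxotetrahydrofuran-2-carboxylic acid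
Conditions: NaNO2, aq. HCl, 0 °C → rt
Reagents that add atoms: none
Why: Nitrous acid deamination of an α-amino acid runs with net retention by double inversion (the α-carboxylate displaces N2 to give an α-lactone, which the γ-carboxyl group opens), so the D configuration is carried into the (R)-lactone acid without any external atom being taken up.

Step 2
Reactants: 2 (R)-5-oxotetrahydrofuran-2-carboxylic acid
Product: 3 (R)-5-oxotetrahydrofuran-2-carbonyl chloride
Conditions: (COCl)2, DMF (cat.), CH2Cl2, 0 °C → rt
Reagents that add atoms: oxalyl chloride, O=C(Cl)C(=O)Cl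
Why: DMF-catalysed acid chloride formation is free of amine base, leaves the γ-lactone untouched and opens no ketene or enol pathway by which the oxygen-bearing stereocentre could be lost.

Step 3
Reactants: 3 (R)-5-oxotetrahydrofuran-2-carbonyl chloride
Product: 4 (R)-5-acetyldihydrofuran-2(3H)-one
Conditions: MeMgBr (1.0 equiv), Fe(acac)3 (3 mol %), THF, −78 °C
Reagents that add atoms: methylmagnesium bromide, C[Mg]Br
Why: Iron-catalysed acylation of a Grignard reagent by an acid chloride (a Kumada-type cross-coupling) is far faster at −78 °C than addition of MeMgBr to the lactone or to the ketone formed, so a single methyl group is transferred and C5 keeps its configuration.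

Step 4
Reactants: 4 (R)-5-acetyldihydrofuran-2(3H)-one
Product: 5 (R)-5-(prop-1-en-2-yl)dihydrofuran-2(3H)-one
Conditions: Zn, CH2Br2, TiCl4, THF, −40 → 5 °C (pre-formed); then 4, CH2Cl2, 0 °C → rt
Reagents that add atoms: dibromomethane, BrCBr
Why: Takai–Lombardo methylenation uses a non-basic gem-dimetallic methylene reagent that attacks ketones but not esters or lactones, so the enolisable α-acyloxy stereocentre, which a basic Wittig ylide would put at risk, stays (R) and the lactone carbonyl survives.

Step 5
Reactants: 6 4-hydroxybenzaldehyde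
Product: 7 4-(tert-butyldimethylsilyloxy)benzaldehyde
Conditions: TBSCl, imidazole, DMF, rt
Reagents that add atoms: tert-butyldimethylsilyl chloride (TBSCl), CC(C)(C)[Si](C)(C)Cl
Why: Imidazole-promoted silylation masks the acidic phenol, which would otherwise quench the carbanions of steps 6 and 8 and, as a phenoxide, switch off the electrophilicity of the aldehyde and later of the pyranone.

Step 6
Reactants: 8 4-methoxy-6-methyl-2H-pyran-2-one; 7 4-(tert-butyldimethylsilyloxy)benzaldehyde
Product: 10 (±)-6-{2-[4-(tert-butyldimethylsilyloxy)phenyl]-2-hydroxyethyl}-4-methoxy-2H-pyran-2-one, via lithium dienolate 9 (not isolated)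
Conditions: LiN(iPr)2 (1.05 equiv), THF, −78 °C; then 7, −78 °C; AcOH
Reagents that add atoms: none
Why: Vinylogous aldol addition, in which amide-base equilibration deprotonates the C6 methyl group to the extended dienolate 9, which adds through its exocyclic carbon to the non-enolisable aldehyde, the new carbinol centre being formed as a racemate that is erased in step 7.

Step 7
Reactants: 10 (±)-6-{2-[4-(tert-butyldimethylsilyloxy)phenyl]-2-hydroxyethyl}-4-methoxy-2H-pyran-2-one
Product: 12 4-methoxy-6-[(E)-4-(tert-butyldimethylsilyloxy)styryl]-2H-pyran-2-one, via benzylic mesylate 11 (not isolated)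
Conditions: MsCl, Et3N, CH2Cl2, 0 °C; then DBU, 0 °C → rt
Reagents that add atoms: none
Why: Mesylation of the benzylic alcohol and E1cB-type elimination through the acidic vinylogous CH2 give the fully conjugated styrylpyranone as the thermodynamically preferred (E)-alkene, and the aryl silyl ether, which would not survive the classical Mg(OMe)2/MeOH condensation, stays in place.

Step 8
Reactants: 5 (R)-5-(prop-1-en-2-yl)dihydrofuran-2(3H)-one; 12 4-methoxy-6-[(E)-4-(tert-butyldimethylsilyloxy)styryl]-2H-pyran-2-one
Product: 15 (E)-3-[4-(tert-butyldimethylsilyloxy)phenyl]-1-{2,4-dihydroxy-3-[(2R)-2-hydroxy-3-methylbut-3-en-1-yl]-6-methoxyphenyl}prop-2-en-1-one, via lactone lithium enolate 13 (not isolated), via open-chain acyl lactone 14 (not isolated)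
Conditions: 5 (1.3 equiv), LiN(iPr)2 (1.25 equiv), THF, −78 °C; 12 (1.0 equiv), −78 → −40 °C; LiN(SiMe3)2 (2.2 equiv), −40 °C → rt; AcOH, −20 °C
Reagents that add atoms: none
Why: Proposed new method: enolate 13 adds in 1,2-fashion to the pyranone carbonyl C2 of 12 (new bond C3'–C4'), the tetrahedral adduct expels the ring oxygen as the cinnamoyl enolate, and internal proton transfer gives the β-keto-lactone enolate of 14, a Claisen-type acyl transfer that this deprotonation makes irreversible. The added LiN(SiMe3)2 keeps the doubly activated CH2 (former pyranone C5, between the enol ether carbon and the cinnamoyl ketone) metalated while acidic phenols build up, and this carbon attacks the lactone carbonyl (new bond C1'–C2') in a 6-(enolexo)-exo-trig Dieckmann-type closure of ring A, after which loss of the tethered C2'' alkoxide and enolisation to the arene provide the thermodynamic sink. The closest known reaction types are the carbanion-induced ring transformations of 2-pyranones (attack, ring opening, recyclisation to an arene) and the base-mediated Claisen cyclisation of 3,5,7-triketo esters and 6-(2-oxoalkyl)-4-hydroxy-2-pyranones to acylphloroglucinols, the new elements being a 4-methoxy-2-pyranone as acyl donor toward a lactone enolate and the coupling of both events in one flask. No stereocentre is created: C2'' comes from 5, its C–O and C–H bonds are never broken, and the transient centre at the lactone α-carbon vanishes on aromatisation. The step needs attack at C2 rather than at C4, C6 or the styryl terminus, which rests on the hard lithium enolate at low temperature, on the donor groups (4-OMe, ring oxygen at C6, para-silyloxy) that lower the electrophilicity of the conjugate positions, on the good enolate leaving group at C2, and on the absence of free amide base when 12 is added, which avoids C3 lithiation. It also needs Claisen rather than aldol folding: the former ring C3=C4 bond holds C2 and C5 cis so that both modes are six-membered, but attack of the lactone α-carbon on the cinnamoyl ketone gives a spiro aldolate with a quaternary carbon that cannot aromatise and can revert, whereas the Claisen product drains off as a stabilised phenoxide.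

Step 9
Reactants: 15 (E)-3-[4-(tert-butyldimethylsilyloxy)phenyl]-1-{2,4-dihydroxy-3-[(2R)-2-hydroxy-3-methylbut-3-en-1-yl]-6-methoxyphenyl}prop-2-en-1-one
Product: 16 (E)-1-{2,4-dihydroxy-3-[(2R)-2-hydroxy-3-methylbut-3-en-1-yl]-6-methoxyphenyl}-3-(4-hydroxyphenyl)prop-2-en-1-one (target)
Conditions: Bu4NF (1.1 equiv), AcOH (1.5 equiv), THF, 0 °C
Reagents that add atoms: none
Why: Fluoride-induced cleavage of the aryl silyl ether is fast at 0 °C, and the acetic acid buffer keeps the 2'-phenol protonated so that oxa-Michael closure of the chalcone to the flavanone does not set in, while the allylic alcohol stereocentre and both alkenes are not touched.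

## Compound list

1 | D-glutamic acid | N[C@H](CCC(=O)O)C(=O)O | starting material
2 | (R)-5-oxotetrahydrofuran-2-carboxylic acid | O=C(O)[C@H]1CCC(=O)O1 | intermediate
3 | (R)-5-oxotetrahydrofuran-2-carbonyl chloride | O=C(Cl)[C@H]1CCC(=O)O1 | intermediate
4 | (R)-5-acetyldihydrofuran-2(3H)-one | CC(=O)[C@H]1CCC(=O)O1 | intermediate
5 | (R)-5-(prop-1-en-2-yl)dihydrofuran-2(3H)-one | C=C(C)[C@H]1CCC(=O)O1 | intermediate
6 | 4-hydroxybenzaldehyde | O=Cc1ccc(O)cc1 | starting material
7 | 4-(tert-butyldimethylsilyloxy)benzaldehyde | O=Cc1ccc(O[Si](C)(C)C(C)(C)C)cc1 | intermediate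
8 | 4-methoxy-6-methyl-2H-pyran-2-one | COC1=CC(=O)OC(C)=C1 | starting material
9 | lithium 4-methoxy-6-methylidene-6H-pyran-2-olate (dienolate of 8) | C=C1C=C(OC)C=C([O-])O1.[Li+] | intermediate
10 | (±)-6-{2-[4-(tert-butyldimethylsilyloxy)phenyl]-2-hydroxyethyl}-4-methoxy-2H-pyran-2-one (racemic) | COC1=CC(=O)OC(CC(O)c2ccc(O[Si](C)(C)C(C)(C)C)cc2)=C1 | intermediate
11 | (±)-1-[4-(tert-butyldimethylsilyloxy)phenyl]-2-(4-methoxy-2-oxo-2H-pyran-6-yl)ethyl methanesulfonate | COC1=CC(=O)OC(CC(OS(C)(=O)=O)c2ccc(O[Si](C)(C)C(C)(C)C)cc2)=C1 | intermediate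
12 | 4-methoxy-6-[(E)-4-(tert-butyldimethylsilyloxy)styryl]-2H-pyran-2-one | COC1=CC(=O)OC(/C=C/c2ccc(O[Si](C)(C)C(C)(C)C)cc2)=C1 | intermediate
13 | lithium (R)-5-(prop-1-en-2-yl)-4,5-dihydrofuran-2-olate (enolate of 5) | C=C(C)[C@H]1CC=C([O-])O1.[Li+] | intermediate
14 | (5R)-3-{(2E,6E)-7-[4-(tert-butyldimethylsilyloxy)phenyl]-3-methoxy-5-oxohepta-2,6-dienoyl}-5-(prop-1-en-2-yl)dihydrofuran-2(3H)-one (C3 undefined, enolised) | C=C(C)[C@H]1CC(C(=O)/C=C(/OC)CC(=O)/C=C/c2ccc(O[Si](C)(C)C(C)(C)C)cc2)C(=O)O1 | intermediate
15 | (E)-3-[4-(tert-butyldimethylsilyloxy)phenyl]-1-{2,4-dihydroxy-3-[(2R)-2-hydroxy-3-methylbut-3-en-1-yl]-6-methoxyphenyl}prop-2-en-1-one | C=C(C)[C@H](O)Cc1c(O)cc(OC)c(C(=O)/C=C/c2ccc(O[Si](C)(C)C(C)(C)C)cc2)c1O | intermediate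
16 | (E)-1-{2,4-dihydroxy-3-[(2R)-2-hydroxy-3-methylbut-3-en-1-yl]-6-methoxyphenyl}-3-(4-hydroxyphenyl)prop-2-en-1-one | C=C(C)[C@H](O)Cc1c(O)cc(OC)c(C(=O)/C=C/c2ccc(O)cc2)c1O | target

## Step count and risks

Total step count: 9.
Longest linear sequence: 6 (steps 1, 2, 3, 4, 8, 9). The pyranone arm (steps 5, 6, 7) joins at step 8.

**Risk 1, step 8.**

What may go wrong:
- The enolate may add in a conjugate sense: addition–elimination at C4 with loss of methoxide (a known mode for softer carbanions), or addition at C6 or at the styryl terminus.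
- The sequence may stall after the first C–C bond, because the lactone carbonyl is then part of an enolate and is a poor electrophile.
- The chain may fold by the aldol mode and then lose hydroxide in a vinylogous sense.
- The lactone enolate may self-condense on warming.

Fallback (sets out from 7, comes back at 15; known chemistry only): ring A is taken from a commercial arene instead of being built. Commercial 5-methoxyresorcinol is protected with MOMCl/iPr2NEt as 1-methoxy-3,5-bis(methoxymethoxy)benzene F1. Directed ortho-lithiation between the two MOM ethers (nBuLi, THF, 0 °C), then CuBr·SMe2 and prenyl bromide, gives 5-methoxy-1,3-bis(methoxymethoxy)-2-(3-methylbut-2-en-1-yl)benzene F2. Shi epoxidation (D-fructose-derived ketone, KHSO5, K2CO3, MeCN/dimethoxymethane/aqueous buffer, 0 °C) should give (R)-3-[4-methoxy-2,6-bis(methoxymethoxy)benzyl]-2,2-dimethyloxirane F3. Al(OiPr)3 in hot toluene isomerises the epoxide, with the secondary C–O bond untouched, to (R)-1-[4-methoxy-2,6-bis(methoxymethoxy)phenyl]-3-methylbut-3-en-2-ol F4. This alcohol is silylated (TBSCl, imidazole) to its tert-butyldimethylsilyl ether F5.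

In parallel, 7 is homologated by a Horner–Wadsworth–Emmons reaction with diethyl (N-methoxy-N-methylcarbamoylmethyl)phosphonate (NaH, THF) to (E)-3-[4-(tert-butyldimethylsilyloxy)phenyl]-N-methoxy-N-methylacrylamide F6. A second directed lithiation of F5 (nBuLi, THF, 0 °C; the two free ring positions are equivalent) and acylation by F6 give the fully protected chalcone F7. HCl in MeOH then removes both MOM groups and the secondary silyl ether to return 15.

**Risk 2, step 4.**

What may go wrong:
- C5 may epimerise through enolisation of the α-acyloxy ketone.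
- Zinc or low-valent titanium may reductively cleave the α-acyloxy C–O bond.
- The lactone carbonyl may be partly methylenated.

Fallback (sets out from 4, comes back at 5): a two-stage Peterson olefination replaces the gem-dimetallic reagent. The non-basic organocerium reagent from Me3SiCH2MgCl and CeCl3 (THF, −78 °C) adds to the ketone to give (5R)-5-[2-hydroxy-1-(trimethylsilyl)propan-2-yl]dihydrofuran-2(3H)-one F8. The carbinol epimers are of no consequence. Aqueous HF in MeCN then eliminates silicon and oxygen to give 5.

**Risk 3, step 6.**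

What may go wrong:
- Kinetic metalation may occur at C3 of the pyranone instead of the methyl group.
- The lithium aldolate may undergo retro-aldol cleavage before the quench.
- The later elimination may be incomplete.

Fallback (sets out from 8, comes back at 12, replacing steps 6 and 7): the alkene is made by olefination rather than by aldol addition and dehydration. Radical bromination of 8 (NBS, dibenzoyl peroxide, PhCF3, reflux) gives 6-(bromomethyl)-4-methoxy-2H-pyran-2-one F9. A Michaelis–Arbuzov reaction with P(OEt)3 (neat, 130 °C) gives diethyl [(4-methoxy-2-oxo-2H-pyran-6-yl)methyl]phosphonate F10. A Horner–Wadsworth–Emmons reaction with 7 (NaH, THF, 0 °C) should deliver 12 directly as the (E)-isomer.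

## Further compounds

F1 | step 8 | 1-methoxy-3,5-bis(methoxymethoxy)benzene | COc1cc(OCOC)cc(OCOC)c1
F2 | step 8 | 5-methoxy-1,3-bis(methoxymethoxy)-2-(3-methylbut-2-en-1-yl)benzene | COc1cc(OCOC)c(CC=C(C)C)c(OCOC)c1
F3 | step 8 | (R)-3-[4-methoxy-2,6-bis(methoxymethoxy)benzyl]-2,2-dimethyloxirane | CC1(C)O[C@@H]1Cc1c(OCOC)cc(OC)cc1OCOC
F4 | step 8 | (R)-1-[4-methoxy-2,6-bis(methoxymethoxy)phenyl]-3-methylbut-3-en-2-ol | C=C(C)[C@H](O)Cc1c(OCOC)cc(OC)cc1OCOC
F5 | step 8 | (R)-tert-butyl({1-[4-methoxy-2,6-bis(methoxymethoxy)phenyl]-3-methylbut-3-en-2-yl}oxy)dimethylsilane | C=C(C)[C@H](O[Si](C)(C)C(C)(C)C)Cc1c(OCOC)cc(OC)cc1OCOC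
F6 | step 8 | (E)-3-[4-(tert-butyldimethylsilyloxy)phenyl]-N-methoxy-N-methylacrylamide | CON(C)C(=O)/C=C/c1ccc(O[Si](C)(C)C(C)(C)C)cc1
F7 | step 8 | (E)-1-{3-[(2R)-2-(tert-butyldimethylsilyloxy)-3-methylbut-3-en-1-yl]-6-methoxy-2,4-bis(methoxymethoxy)phenyl}-3-[4-(tert-butyldimethylsilyloxy)phenyl]prop-2-en-1-one | C=C(C)[C@H](O[Si](C)(C)C(C)(C)C)Cc1c(OCOC)cc(OC)c(C(=O)/C=C/c2ccc(O[Si](C)(C)C(C)(C)C)cc2)c1OCOC
F8 | step 4 | (5R)-5-[2-hydroxy-1-(trimethylsilyl)propan-2-yl]dihydrofuran-2(3H)-one | CC(O)(C[Si](C)(C)C)[C@H]1CCC(=O)O1
F9 | step 6 | 6-(bromomethyl)-4-methoxy-2H-pyran-2-one | COC1=CC(=O)OC(CBr)=C1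
F10 | step 6 | diethyl [(4-methoxy-2-oxo-2H-pyran-6-yl)methyl]phosphonate | CCOP(=O)(CC1=CC(OC)=CC(=O)O1)OCC
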